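The seven-membered ring is disconnected between C4, the carbinol carbon that carries the anisate, and C5, the ring CH2 next to the methyl-bearing alkene carbon C6 (azulene numbering). C4–C5–C6=C7 is a homoallylic, β,γ-unsaturated array, the retron of a diene 1,4-hydroacylation. The precursor 15 is a monocyclic, fully decorated cyclopentane with a formyl group on C3a and, trans to it on quaternary C8a, an (E)-3-methylbuta-1,3-dienyl group. A cationic rhodium catalyst adds the aldehyde C–H across the diene: the C4–C5 bond, the trans-fused seven-membered ring, the C4 carbonyl and the C6=C7 alkene arise in one reagent-free isomerisation; hydroxyl-directed reduction then sets C4.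

Key step: step 11

Assumption: azulene numbering of the target (C1 acetoxy, C3 carbinol, C3a/C8a ring fusion, C4 anisoyloxy, C6=C7 alkene) is used for the corresponding atoms of all intermediates; 1, 7, 8 and 18 are taken as commercial, and the tertiary hydroxyl of 6 is carried unprotected (as its lithium alkoxide) through step 6.

Step 1
Reactants: 1 (4R)-4-{[tert-butyl(dimethyl)silyl]oxy}cyclopent-2-en-1-one
Product: 2 tert-butyl(dimethyl){[(1R,2R)-2-methyl-4-(trimethylsilyloxy)cyclopent-3-en-1-yl]oxy}silane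
Conditions: MeMgBr, CuBr·SMe2 (10 mol %), Me3SiCl, HMPA, THF, −78 °C
Reagents that add atoms: methylmagnesium bromide C[Mg]Br; chlorotrimethylsilane C[Si](C)(C)Cl
Why: Copper-catalysed conjugate addition of the Grignard reagent with in situ O-silylation of the enolate should put the methyl group trans to the silyloxy group (a centre erased in step 2) and fix the position of the enol double bond for the dehydrogenation.

Step 2
Reactants: 2 tert-butyl(dimethyl){[(1R,2R)-2-methyl-4-(trimethylsilyloxy)cyclopent-3-en-1-yl]oxy}silane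
Product: 3 (4R)-4-{[tert-butyl(dimethyl)silyl]oxy}-3-methylcyclopent-2-en-1-one
Conditions: Pd(OAc)2 (10 mol %), O2 (1 atm), DMSO, rt
Reagents that add atoms: none
Why: Saegusa–Ito dehydrogenation of the silyl enol ether (C-palladation, then β-hydride elimination of the tertiary C–H) should give the β-methyl enone with the silyloxy stereocentre untouched.

Step 3
Reactants: 3 (4R)-4-{[tert-butyl(dimethyl)silyl]oxy}-3-methylcyclopent-2-en-1-one
Product: 4 (1R,4R)-4-{[tert-butyl(dimethyl)silyl]oxy}-3-methyl-1-(propan-2-yl)cyclopent-2-en-1-ol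
Conditions: iPrMgCl, CeCl3, THF, −78 °C
Reagents that add atoms: isopropylmagnesium chloride CC(C)[Mg]Cl
Why: Organocerium 1,2-addition to the enone carbonyl (no conjugate addition, little enolisation) from the face opposite to the silyloxy group should set the tertiary carbinol (future C3) as R, the minor diastereomer being removable by chromatography.

Step 4
Reactants: 4 (1R,4R)-4-{[tert-butyl(dimethyl)silyl]oxy}-3-methyl-1-(propan-2-yl)cyclopent-2-en-1-ol
Product: 5 (1R,4R)-3-methyl-1-(propan-2-yl)cyclopent-2-ene-1,4-diol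
Conditions: Bu4NF, THF, 0 °C to rt
Reagents that add atoms: none
Why: Fluoride-mediated silyl ether cleavage under non-acidic conditions should spare the ionisable tertiary allylic alcohol and leave both stereocentres unchanged.

Step 5
Reactants: 5 (1R,4R)-3-methyl-1-(propan-2-yl)cyclopent-2-ene-1,4-diol
Product: 6 (4R)-4-hydroxy-2-methyl-4-(propan-2-yl)cyclopent-2-en-1-one
Conditions: MnO2, CH2Cl2, rt
Reagents that add atoms: none
Why: Chemoselective allylic oxidation with manganese dioxide can only touch the secondary allylic alcohol, so the relay stereocentre becomes the future C1 carbonyl and the R tertiary carbinol remains as the single stereocentre.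

Step 6
Reactants: 6 (4R)-4-hydroxy-2-methyl-4-(propan-2-yl)cyclopent-2-en-1-one; 7 1,3-dithiane; 8 (2E)-1,4-dibromo-2-methylbut-2-ene
Product: 11 (2E)-4-[(1R,2R,3R)-2-(1,3-dithian-2-yl)-3-hydroxy-1-methyl-5-oxo-3-(propan-2-yl)cyclopentyl]-2-methylbut-2-en-1-yl acetate, via dilithium enolate-alkoxide 9 (not isolated), via allylic bromide 10 (not isolated)
Conditions: 7 (2.3 equiv), n-BuLi, THF, −30 °C; 6, HMPA, −78 °C; 8 (3 equiv), −78 to −30 °C; AcOH (1 equiv), then Bu4NOAc, rt
Reagents that add atoms: tetrabutylammonium acetate CCCC[N+](CCCC)(CCCC)CCCC.CC(=O)[O-]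
Why: Tandem conjugate addition–enolate alkylation (three-component coupling) followed by SN2 acetate displacement: the lithiated dithiane should add 1,4 (HMPA) to the lithium alkoxide of 6 on the face opposite to the isopropyl group, and the tetrasubstituted enolate should be alkylated trans to the new dithianyl group at the less hindered, prenyl-type CH2Br of 8 (remote from its methyl group), which sets C3a (R) and quaternary C8a (R).

Step 7
Reactants: 11 (2E)-4-[(1R,2R,3R)-2-(1,3-dithian-2-yl)-3-hydroxy-1-methyl-5-oxo-3-(propan-2-yl)cyclopentyl]-2-methylbut-2-en-1-yl acetate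
Product: 12 (2E)-4-[(1R,2R,3R,5S)-2-(1,3-dithian-2-yl)-3,5-dihydroxy-1-methyl-3-(propan-2-yl)cyclopentyl]-2-methylbut-2-en-1-yl acetate
Conditions: Me4NBH(OAc)3, MeCN/AcOH (1:1), −30 to 0 °C
Reagents that add atoms: none
Why: Hydroxyl-directed (Evans–Saksena) reduction, in which the tertiary hydroxyl binds boron and delivers hydride intramolecularly to its own face of the β-ketone, should give the 1,3-anti diol, that is the C1 carbinol (S) trans to the tertiary OH and cis to the side chain.

Step 8
Reactants: 12 (2E)-4-[(1R,2R,3R,5S)-2-(1,3-dithian-2-yl)-3,5-dihydroxy-1-methyl-3-(propan-2-yl)cyclopentyl]-2-methylbut-2-en-1-yl acetate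
Product: 13 (2E)-4-[(1R,2R,3R,5S)-5-(acetyloxy)-2-(1,3-dithian-2-yl)-3-hydroxy-1-methyl-3-(propan-2-yl)cyclopentyl]-2-methylbut-2-en-1-yl acetate
Conditions: Ac2O, pyridine, DMAP (cat.), CH2Cl2, rt
Reagents that add atoms: acetic anhydride CC(=O)OC(C)=O
Why: DMAP-catalysed acylation should esterify only the secondary C1 hydroxyl, the hindered tertiary alcohol being inert under these conditions, with no change at any stereocentre.

Step 9
Reactants: 13 (2E)-4-[(1R,2R,3R,5S)-5-(acetyloxy)-2-(1,3-dithian-2-yl)-3-hydroxy-1-methyl-3-(propan-2-yl)cyclopentyl]-2-methylbut-2-en-1-yl acetate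
Product: 14 (1S,2R,3R,4R)-3-(1,3-dithian-2-yl)-4-hydroxy-2-methyl-2-[(1E)-3-methylbuta-1,3-dien-1-yl]-4-(propan-2-yl)cyclopentyl acetate
Conditions: Pd(PPh3)4 (5 mol %), Et3N, 1,4-dioxane, 90 °C
Reagents that add atoms: none
Why: Palladium-catalysed 1,4-elimination of the primary allylic acetate (Tsuji-type diene synthesis via a π-allylpalladium whose only β-hydrogens sit on C8) should give the (E)-1,3-diene regiospecifically while the non-allylic C1 acetate stays in place.

Step 10
Reactants: 14 (1S,2R,3R,4R)-3-(1,3-dithian-2-yl)-4-hydroxy-2-methyl-2-[(1E)-3-methylbuta-1,3-dien-1-yl]-4-(propan-2-yl)cyclopentyl acetate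
Product: 15 (1S,2R,3R,4R)-3-formyl-4-hydroxy-2-methyl-2-[(1E)-3-methylbuta-1,3-dien-1-yl]-4-(propan-2-yl)cyclopentyl acetate
Conditions: MeI, CaCO3, MeCN/H2O (9:1), 45 °C
Reagents that add atoms: water O
Why: Alkylative hydrolysis of the dithioacetal (S-methylation, then hydrolysis buffered by CaCO3) should unmask the aldehyde without touching diene, acetate or tertiary alcohol, the formyl group remaining trans to the dienyl group, which is also the thermodynamically preferred arrangement.

Step 11
Reactants: 15 (1S,2R,3R,4R)-3-formyl-4-hydroxy-2-methyl-2-[(1E)-3-methylbuta-1,3-dien-1-yl]-4-(propan-2-yl)cyclopentyl acetate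
Product: 16 (1S,3R,3aR,8aR)-3-hydroxy-6,8a-dimethyl-4-oxo-3-(propan-2-yl)-1,2,3,3a,4,5,8,8a-octahydroazulen-1-yl acetate
Conditions: [Rh(dppe)]ClO4 (10 mol %; dppe = Ph2PCH2CH2PPh2), ClCH2CH2Cl, 65 °C
Reagents that add atoms: none
Why: Monovalent rhodium should insert into the aldehyde C–H bond, the proximal C7=C8 double bond then inserts into Rh–H with hydrogen going to C8, and the resulting acyl(η3-allyl)rhodium (C5–C6–C7) reductively eliminates at its unsubstituted terminus C5 to form the C4–C5 bond. The closest known reaction type is the rhodium-catalysed intramolecular hydroacylation of 4,6-dienals to cyclohept-3-enones, the substrate class to which 15 belongs. The seven-membered ring closes by C–C reductive elimination from an eight-membered acyl(σ-allyl)rhodacycle (formally a 7-endo closure onto the diene terminus), and the ring constraint makes the new C6=C7 bond cis. No stereocentre is created; C3a and C8a are carried over, so the trans ring fusion follows from the trans arrangement set in step 6. The step needs seven- over five-membered closure and no decarbonylation: closure at C7 would give a strained trans-fused bicyclo[3.3.0]octanone and C5 is the unhindered allyl terminus, while the chelating diphosphine on cationic rhodium disfavours CO extrusion.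

Step 12
Reactants: 16 (1S,3R,3aR,8aR)-3-hydroxy-6,8a-dimethyl-4-oxo-3-(propan-2-yl)-1,2,3,3a,4,5,8,8a-octahydroazulen-1-yl acetate
Product: 17 (1S,3R,3aS,4S,8aR)-3,4-dihydroxy-6,8a-dimethyl-3-(propan-2-yl)-1,2,3,3a,4,5,8,8a-octahydroazulen-1-yl acetate
Conditions: Me4NBH(OAc)3, MeCN/AcOH (1:1), −30 °C
Reagents that add atoms: none
Why: A second hydroxyl-directed (Evans–Saksena) reduction, in which the C3 hydroxyl lying on the α-face gauche to the C4 carbonyl delivers hydride to that face, should give the 4S alcohol and override the intrinsic preference for attack anti to the angular methyl.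

Step 13
Reactants: 17 (1S,3R,3aS,4S,8aR)-3,4-dihydroxy-6,8a-dimethyl-3-(propan-2-yl)-1,2,3,3a,4,5,8,8a-octahydroazulen-1-yl acetate; 18 4-methoxybenzoyl chloride
Product: 19 (1S,3R,3aS,4S,8aR)-1-(acetyloxy)-3-hydroxy-6,8a-dimethyl-3-(propan-2-yl)-1,2,3,3a,4,5,8,8a-octahydroazulen-4-yl 4-methoxybenzoate
Conditions: 18, Et3N, DMAP (cat.), CH2Cl2, 0 °C to rt
Reagents that add atoms: none
Why: DMAP-catalysed esterification (nucleophilic acyl substitution) should acylate the only secondary hydroxyl, the tertiary C3 hydroxyl being unreactive, with no stereocentre affected.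

Compound list
1 | (4R)-4-{[tert-butyl(dimethyl)silyl]oxy}cyclopent-2-en-1-one | O=C1C=C[C@H](O[Si](C)(C)C(C)(C)C)C1 | starting material
2 | tert-butyl(dimethyl){[(1R,2R)-2-methyl-4-(trimethylsilyloxy)cyclopent-3-en-1-yl]oxy}silane (methyl trans to OTBS) | C[C@@H]1C=C(O[Si](C)(C)C)C[C@H]1O[Si](C)(C)C(C)(C)C | intermediate
3 | (4R)-4-{[tert-butyl(dimethyl)silyl]oxy}-3-methylcyclopent-2-en-1-one | CC1=CC(=O)C[C@H]1O[Si](C)(C)C(C)(C)C | intermediate
4 | (1R,4R)-4-{[tert-butyl(dimethyl)silyl]oxy}-3-methyl-1-(propan-2-yl)cyclopent-2-en-1-ol (isopropyl trans to OTBS) | CC1=C[C@](O)(C(C)C)C[C@H]1O[Si](C)(C)C(C)(C)C | intermediate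
5 | (1R,4R)-3-methyl-1-(propan-2-yl)cyclopent-2-ene-1,4-diol (cis diol) | CC1=C[C@](O)(C(C)C)C[C@H]1O | intermediate
6 | (4R)-4-hydroxy-2-methyl-4-(propan-2-yl)cyclopent-2-en-1-one | CC1=C[C@](O)(C(C)C)CC1=O | intermediate
7 | 1,3-dithiane | C1CSCSC1 | starting material
8 | (2E)-1,4-dibromo-2-methylbut-2-ene | BrC/C=C(\C)CBr | starting material
9 | dilithium (3R,4R)-3-(1,3-dithian-2-yl)-2-methyl-4-(propan-2-yl)cyclopent-1-ene-1,4-bis(olate) (not isolated) | CC1=C(O[Li])C[C@@](O[Li])(C(C)C)[C@@H]1C2SCCCS2 | intermediate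
10 | lithium (1R,2R,3R)-3-[(2E)-4-bromo-3-methylbut-2-en-1-yl]-2-(1,3-dithian-2-yl)-3-methyl-4-oxo-1-(propan-2-yl)cyclopentan-1-olate (not isolated) | S1CCCSC1[C@@H]2[C@@](C)(C/C=C(\C)CBr)C(=O)C[C@@]2(O[Li])C(C)C | intermediate
11 | (2E)-4-[(1R,2R,3R)-2-(1,3-dithian-2-yl)-3-hydroxy-1-methyl-5-oxo-3-(propan-2-yl)cyclopentyl]-2-methylbut-2-en-1-yl acetate | S1CCCSC1[C@@H]2[C@@](C)(C/C=C(\C)COC(C)=O)C(=O)C[C@@]2(O)C(C)C | intermediate
12 | (2E)-4-[(1R,2R,3R,5S)-2-(1,3-dithian-2-yl)-3,5-dihydroxy-1-methyl-3-(propan-2-yl)cyclopentyl]-2-methylbut-2-en-1-yl acetate | S1CCCSC1[C@@H]2[C@@](C)(C/C=C(\C)COC(C)=O)[C@@H](O)C[C@@]2(O)C(C)C | intermediate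
13 | (2E)-4-[(1R,2R,3R,5S)-5-(acetyloxy)-2-(1,3-dithian-2-yl)-3-hydroxy-1-methyl-3-(propan-2-yl)cyclopentyl]-2-methylbut-2-en-1-yl acetate | S1CCCSC1[C@@H]2[C@@](C)(C/C=C(\C)COC(C)=O)[C@@H](OC(C)=O)C[C@@]2(O)C(C)C | intermediate
14 | (1S,2R,3R,4R)-3-(1,3-dithian-2-yl)-4-hydroxy-2-methyl-2-[(1E)-3-methylbuta-1,3-dien-1-yl]-4-(propan-2-yl)cyclopentyl acetate | S1CCCSC1[C@@H]2[C@@](C)(/C=C/C(C)=C)[C@@H](OC(C)=O)C[C@@]2(O)C(C)C | intermediate
15 | (1S,2R,3R,4R)-3-formyl-4-hydroxy-2-methyl-2-[(1E)-3-methylbuta-1,3-dien-1-yl]-4-(propan-2-yl)cyclopentyl acetate | O=C[C@@H]1[C@@](C)(/C=C/C(C)=C)[C@@H](OC(C)=O)C[C@@]1(O)C(C)C | intermediate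
16 | (1S,3R,3aR,8aR)-3-hydroxy-6,8a-dimethyl-4-oxo-3-(propan-2-yl)-1,2,3,3a,4,5,8,8a-octahydroazulen-1-yl acetate (trans-fused) | O=C1CC(C)=CC[C@@]2(C)[C@@H](OC(C)=O)C[C@@](O)(C(C)C)[C@H]12 | intermediate
17 | (1S,3R,3aS,4S,8aR)-3,4-dihydroxy-6,8a-dimethyl-3-(propan-2-yl)-1,2,3,3a,4,5,8,8a-octahydroazulen-1-yl acetate | O[C@H]1CC(C)=CC[C@@]2(C)[C@@H](OC(C)=O)C[C@@](O)(C(C)C)[C@H]12 | intermediate
18 | 4-methoxybenzoyl chloride | COc1ccc(cc1)C(Cl)=O | starting material
19 | (1S,3R,3aS,4S,8aR)-1-(acetyloxy)-3-hydroxy-6,8a-dimethyl-3-(propan-2-yl)-1,2,3,3a,4,5,8,8a-octahydroazulen-4-yl 4-methoxybenzoate | COc1ccc(C(=O)O[C@H]2CC(C)=CC[C@@]3(C)[C@@H](OC(C)=O)C[C@@](O)(C(C)C)[C@H]23)cc1 | target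

Total step count: 13. Longest linear sequence: 13 steps (1 to 19).

Steps most likely to fail

Step 11. The acylrhodium hydride may lose CO (decarbonylation), the allyl intermediate may couple at its inner terminus, or rhodium hydride may move the new double bond into conjugation with the ketone. The fallback sets out from 6 and comes back at 16, and closes the ring by metathesis instead. Compound 6 would undergo the same dithiane addition but with allyl bromide as the electrophile, giving allyl ketone F1. Hydroxyl-directed reduction with Me4NBH(OAc)3 would give diol F2, acetylation would give acetate F3, and hydrolysis with MeI/CaCO3 would give aldehyde F4. Indium-mediated Barbier addition of 3-bromo-2-methylprop-1-ene (In powder, THF/H2O) would form the C4–C5 bond intermolecularly and give homoallylic alcohol F5 as both carbinol epimers. Ring-closing metathesis with the second-generation Grubbs catalyst would close the seven-membered ring at C6=C7 to give hydroazulenol F6 as both C4 epimers, and Dess–Martin oxidation would converge these on ketone 16.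

Step 6. The congested tetrasubstituted enolate may be alkylated at the wrong bromomethyl terminus of the unsymmetrical dibromide, or the alkoxide oxygen may be alkylated instead. The fallback sets out from 6 and comes back at 14, replacing the alkylation by an aldol addition. Enolate 9, generated from 6 as before, would be transmetallated with ZnCl2 and trapped with 3-methylbut-2-enal to give aldol F7 (both carbinol epimers, which later converge). Selective acetylation of its secondary allylic hydroxyl would give allylic acetate F8, hydroxyl-directed reduction of the ketone would give alcohol F9, and a second acetylation would give diacetate F10. Elimination of the secondary allylic acetate with Pd(PPh3)4/Et3N, where the only β-hydrogens are on the two methyl groups, would give diene 14.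

Step 12. Ligand exchange at the hindered tertiary alcohol may be too slow to direct the hydride, so that external hydride attacks anti to the angular methyl and gives the wrong C4 configuration. The fallback sets out from 16 and comes back at 19, using substrate-controlled reduction and an invertive esterification. Non-directed reduction with NaBH4/CeCl3·7H2O from the open β-face would give the 4-epi alcohol F11. Mitsunobu esterification of F11 with 4-methoxybenzoic acid (PPh3, DIAD) would invert C4 and give target 19 directly.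

Further compounds
F1 | step 11 | (2R,3R,4R)-3-(1,3-dithian-2-yl)-4-hydroxy-2-methyl-4-(propan-2-yl)-2-(prop-2-en-1-yl)cyclopentan-1-one | S1CCCSC1[C@@H]2[C@@](C)(CC=C)C(=O)C[C@@]2(O)C(C)C
F2 | step 11 | (1R,3S,4R,5R)-5-(1,3-dithian-2-yl)-4-methyl-1-(propan-2-yl)-4-(prop-2-en-1-yl)cyclopentane-1,3-diol | S1CCCSC1[C@@H]2[C@@](C)(CC=C)[C@@H](O)C[C@@]2(O)C(C)C
F3 | step 11 | (1S,2R,3R,4R)-3-(1,3-dithian-2-yl)-4-hydroxy-2-methyl-4-(propan-2-yl)-2-(prop-2-en-1-yl)cyclopentyl acetate | S1CCCSC1[C@@H]2[C@@](C)(CC=C)[C@@H](OC(C)=O)C[C@@]2(O)C(C)C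
F4 | step 11 | (1S,2R,3R,4R)-3-formyl-4-hydroxy-2-methyl-4-(propan-2-yl)-2-(prop-2-en-1-yl)cyclopentyl acetate | O=C[C@@H]1[C@@](C)(CC=C)[C@@H](OC(C)=O)C[C@@]1(O)C(C)C
F5 | step 11 | (1S,2R,3S,4R)-4-hydroxy-3-(1-hydroxy-3-methylbut-3-en-1-yl)-2-methyl-4-(propan-2-yl)-2-(prop-2-en-1-yl)cyclopentyl acetate (both carbinol epimers) | C=C(C)CC(O)[C@@H]1[C@@](C)(CC=C)[C@@H](OC(C)=O)C[C@@]1(O)C(C)C
F6 | step 11 | (1S,3R,3aS,8aR)-3,4-dihydroxy-6,8a-dimethyl-3-(propan-2-yl)-1,2,3,3a,4,5,8,8a-octahydroazulen-1-yl acetate (both C4 epimers) | OC1CC(C)=CC[C@@]2(C)[C@@H](OC(C)=O)C[C@@](O)(C(C)C)[C@H]12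
F7 | step 6 | 3-(1,3-dithian-2-yl)-4-hydroxy-2-(1-hydroxy-3-methylbut-2-en-1-yl)-2-methyl-4-(propan-2-yl)cyclopentan-1-one, ring stereocentres as in 11 (both carbinol epimers) | S1CCCSC1[C@@H]2[C@@](C)(C(O)C=C(C)C)C(=O)C[C@@]2(O)C(C)C
F8 | step 6 | 1-[2-(1,3-dithian-2-yl)-3-hydroxy-1-methyl-5-oxo-3-(propan-2-yl)cyclopentyl]-3-methylbut-2-en-1-yl acetate, ring stereocentres as in 11 | S1CCCSC1[C@@H]2[C@@](C)(C(OC(C)=O)C=C(C)C)C(=O)C[C@@]2(O)C(C)C
F9 | step 6 | 1-[2-(1,3-dithian-2-yl)-3,5-dihydroxy-1-methyl-3-(propan-2-yl)cyclopentyl]-3-methylbut-2-en-1-yl acetate, ring stereocentres as in 12 | S1CCCSC1[C@@H]2[C@@](C)(C(OC(C)=O)C=C(C)C)[C@@H](O)C[C@@]2(O)C(C)C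
F10 | step 6 | 1-[5-(acetyloxy)-2-(1,3-dithian-2-yl)-3-hydroxy-1-methyl-3-(propan-2-yl)cyclopentyl]-3-methylbut-2-en-1-yl acetate, ring stereocentres as in 13 | S1CCCSC1[C@@H]2[C@@](C)(C(OC(C)=O)C=C(C)C)[C@@H](OC(C)=O)C[C@@]2(O)C(C)C
F11 | step 12 | (1S,3R,3aS,4R,8aR)-3,4-dihydroxy-6,8a-dimethyl-3-(propan-2-yl)-1,2,3,3a,4,5,8,8a-octahydroazulen-1-yl acetate (C4 epimer of 17) | O[C@@H]1CC(C)=CC[C@@]2(C)[C@@H](OC(C)=O)C[C@@](O)(C(C)C)[C@H]12
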